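The 2H-chromene is cut across its pyran ring at O1–C2 and C3–C4. The feature exploited is that C4 is sp2 in the target while the quaternary C2, two atoms away in the same ring, carries a two-carbon arm (C1'–C2'): C4 can therefore serve as a disposable stereocentre and the arm as a tether. A salicylaldehyde and 3-methylbut-3-en-1-ol are joined in one chiral-acid-catalysed operation, a Prins cyclization that forms C3–C4 followed by capture of the C2 cation by the phenol oxygen, giving an O–CH2–CH2-bridged chroman. Eliminative opening of the bridge later installs C3=C4 and frees C2' for coupling with an iodoalkenyl butenolide.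

Key step: step 3

Remark on the chemistry: locants O1, C2, C3, C4, C4a to C8a are those of the chromene and C1', C2' onward count along the side chain from C2; the chiral acid of step 3 is taken as the enantiomer that forms the benzylic carbon with the R configuration.

Step 1
Reactants: 1 2-methylbenzene-1,4-diol (methylhydroquinone)
Product: 2 2-methyl-4-(triisopropylsilyloxy)phenol
Conditions: TIPSCl (1.0 equiv), imidazole, DMF, 0 °C
Reagents that add atoms: triisopropylsilyl chloride, CC(C)[Si](Cl)(C(C)C)C(C)C
Why: O-silylation with a bulky silyl chloride should go to the C4 hydroxyl, which unlike the C1 hydroxyl has no ortho methyl group, and leaves free the phenol that is needed for ortho-formylation and later becomes O1.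

Step 2
Reactants: 2 2-methyl-4-(triisopropylsilyloxy)phenol
Product: 3 2-hydroxy-3-methyl-5-(triisopropylsilyloxy)benzaldehyde
Conditions: MgCl2, Et3N, (CH2O)n, MeCN, reflux
Reagents that add atoms: paraformaldehyde (as formaldehyde), C=O
Why: magnesium-phenoxide-directed ortho-formylation (Casnati–Skattebøl type) can only reach the single free position ortho to the phenol and so installs the aldehyde carbon that becomes C4.

Step 3
Reactants: 3 2-hydroxy-3-methyl-5-(triisopropylsilyloxy)benzaldehyde; 4 3-methylbut-3-en-1-ol
Product: 7 (2S,6R)-2,10-dimethyl-8-(triisopropylsilyloxy)-3,4-dihydro-2H,6H-2,6-methano-1,5-benzodioxocine (a chroman with 2S,4R configuration whose C4 oxygen is tied to C2 by an O–CH2–CH2 bridge), via oxocarbenium ion 5 (not isolated), via tertiary carbocation 6 (not isolated)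
Conditions: 4 (1.5 equiv), chiral confined imidodiphosphorimidate Brønsted acid (5 mol%), 5 Å MS, cyclohexane, 0 °C → rt
Reagents that add atoms: none
Why: Proposed new method: the acid condenses 3 with 4 to oxocarbenium ion 5 (the O-alkylated ortho-quinone methide of the salicylaldehyde), the terminal alkene carbon attacks its carbon C4 in a Prins cyclization (C3–C4), and the tertiary cation 6 at C2 is captured by the phenol oxygen (O1–C2), directly or after reversible proton loss to the exocyclic alkene and re-protonation by the same strong acid, so that overall a formal intramolecular [4+2] cycloaddition of the ortho-quinone methide with its tethered alkene takes place. The closest known reaction types are the catalytic asymmetric Prins cyclization of salicylaldehydes with this same alcohol, which stops at the 4-methylenetetrahydropyran, and the hydroalkoxylation of 1,1-disubstituted alkenes by the same class of confined strong acids; their merger into one Prins bicyclization has not been shown. The tetrahydropyran ring closes 6-endo-trig at the alkene with both alkene carbons inside the ring, and the chroman ring then closes by O-attack on the ring cation across that tetrahydropyran, a bridging closure that gives the bicyclo[3.3.1] ether. C4 (R) is set by the chiral counter-anion that shields one face of the oxocarbenium ion, with the free ortho hydroxyl anchoring the substrate, and C2 (S) is set by the substrate, because the O–CH2–CH2 bridge lets the phenol reach only the face of the cation on the side of the aryl group, so its configuration follows from C4 by ring constraint alone. The step needs enantiofacial control (catalyst), Markovnikov capture of the cation instead of its loss as an alkene (all protonation equilibria should drain into the bicyclic ether, the only product without an acid-labile alkene) and no ionisation of the benzylic C4–O bond before the second ring has closed (non-polar solvent, low temperature).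

Step 4
Reactants: 7 (2S,6R)-2,10-dimethyl-8-(triisopropylsilyloxy)-3,4-dihydro-2H,6H-2,6-methano-1,5-benzodioxocine
Product: 9 2-[(2S)-2,8-dimethyl-6-(triisopropylsilyloxy)-2H-chromen-2-yl]ethan-1-ol, via trimethylsilyl ether 8 (not isolated)
Conditions: TMSOTf, 2,6-di-tert-butyl-4-methylpyridine, CH2Cl2, −40 → 0 °C; then aq. citric acid, THF
Reagents that add atoms: none
Why: silylation of the more basic bridging dialkyl ether oxygen lets the benzylic C4–O bond ionise to a cation stabilised by the ortho ring oxygen O1 and the hindered base removes a C3 proton, an E1 dealkoxylative elimination of a 4-alkoxychroman to the 2H-chromene (known with protic acids) that should be irreversible here because the departing oxygen leaves capped as a silyl ether; C2 is not involved and keeps its configuration while the C4 stereocentre is erased.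

Step 5
Reactants: 9 2-[(2S)-2,8-dimethyl-6-(triisopropylsilyloxy)-2H-chromen-2-yl]ethan-1-ol
Product: 10 (2S)-2-(2-iodoethyl)-2,8-dimethyl-6-(triisopropylsilyloxy)-2H-chromene
Conditions: PPh3, I2, imidazole, CH2Cl2, 0 °C
Reagents that add atoms: iodine, [I][I]
Why: Appel iodination of the unhindered primary alcohol runs under neutral conditions that should leave the acid-sensitive chromene and the aryl silyl ether untouched.

Step 6
Reactants: 11 (R)-epichlorohydrin
Product: 12 (2R)-1-chloropent-4-yn-2-ol
Conditions: HC≡CH, n-BuLi, THF, −78 °C; BF3·OEt2, then 11; aq. NH4Cl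
Reagents that add atoms: acetylene (as lithium acetylide), C#C
Why: BF3-assisted SN2 opening of the epoxide by lithium acetylide at the unsubstituted ring carbon keeps the carbinol stereocentre, which comes from the chiral pool and becomes C5 of the butenolide.

Step 7
Reactants: 12 (2R)-1-chloropent-4-yn-2-ol
Product: 14 (2R,4E)-1-chloro-5-iodo-4-methylpent-4-en-2-ol, via alkenylalane 13 (not isolated)
Conditions: Me3Al, Cp2ZrCl2 (cat.), CH2Cl2, 0 °C → rt; then I2, THF, −30 °C
Reagents that add atoms: trimethylaluminium, C[Al](C)C; iodine, [I][I]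
Why: zirconium-catalysed Negishi carboalumination adds methyl and aluminium syn across the terminal alkyne with aluminium at the terminus, and iodinolysis with retention fixes the E-trisubstituted alkene.

Step 8
Reactants: 14 (2R,4E)-1-chloro-5-iodo-4-methylpent-4-en-2-ol
Product: 15 (2R)-2-[(2E)-3-iodo-2-methylprop-2-en-1-yl]oxirane
Conditions: K2CO3, MeOH, rt
Reagents that add atoms: none
Why: intramolecular Williamson closure of the chlorohydrin displaces chloride at the primary carbon, so the stereocentre is not touched.

Step 9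
Reactants: 15 (2R)-2-[(2E)-3-iodo-2-methylprop-2-en-1-yl]oxirane; 16 (phenylsulfanyl)acetic acid
Product: 18 (5R)-5-[(2E)-3-iodo-2-methylprop-2-en-1-yl]-3-(phenylsulfanyl)oxolan-2-one as a mixture of C3 epimers, via γ-hydroxy acid 17 (not isolated)
Conditions: 16, LDA (2.1 equiv), THF, −78 → 0 °C; then 15, rt; aq. HCl; TsOH (cat.), toluene, 60 °C
Reagents that add atoms: none
Why: the sulfur-stabilised carboxylate dianion opens the epoxide at its terminal carbon (SN2) and acid-catalysed lactonisation of the γ-hydroxy acid follows, so C5 is retained and the C3 configuration is of no consequence.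

Step 10
Reactants: 18 (5R)-5-[(2E)-3-iodo-2-methylprop-2-en-1-yl]-3-(phenylsulfanyl)oxolan-2-one; 19 5-bromo-2-methylpent-2-ene
Product: 20 (5R)-5-[(2E)-3-iodo-2-methylprop-2-en-1-yl]-3-(4-methylpent-3-en-1-yl)-3-(phenylsulfanyl)oxolan-2-one as a mixture of C3 epimers
Conditions: LDA, THF, −78 °C; then 19, DMPU, −78 → 0 °C
Reagents that add atoms: none
Why: SN2 alkylation of the α-sulfanyl lactone enolate with the primary bromide installs the side chain at C3, whose configuration is erased in the next step.

Step 11
Reactants: 20 (5R)-5-[(2E)-3-iodo-2-methylprop-2-en-1-yl]-3-(4-methylpent-3-en-1-yl)-3-(phenylsulfanyl)oxolan-2-one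
Product: 22 (5R)-5-[(2E)-3-iodo-2-methylprop-2-en-1-yl]-3-(4-methylpent-3-en-1-yl)furan-2(5H)-one, via sulfoxide 21 (not isolated)
Conditions: mCPBA (1.0 equiv), CH2Cl2, −78 °C; then toluene, CaCO3, 110 °C
Reagents that add atoms: none
Why: sulfide oxidation is much faster than alkene epoxidation at low temperature, and thermal syn-elimination of the sulfoxide toward the ring CH2 should give the conjugated endocyclic butenolide without touching C5.

Step 12
Reactants: 10 (2S)-2-(2-iodoethyl)-2,8-dimethyl-6-(triisopropylsilyloxy)-2H-chromene; 22 (5R)-5-[(2E)-3-iodo-2-methylprop-2-en-1-yl]-3-(4-methylpent-3-en-1-yl)furan-2(5H)-one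
Product: 24 (5R)-5-[(2E)-5-[(2S)-2,8-dimethyl-6-(triisopropylsilyloxy)-2H-chromen-2-yl]-2-methylpent-2-en-1-yl]-3-(4-methylpent-3-en-1-yl)furan-2(5H)-one, via alkylzinc iodide 23 (not isolated)
Conditions: 10, Zn dust (activated with BrCH2CH2Br, TMSCl), DMA, 40 °C; then 22, PdCl2(dppf) (5 mol%), THF, rt → 45 °C
Reagents that add atoms: none
Why: Negishi sp3–sp2 cross-coupling of a primary alkylzinc iodide with an iodoalkene proceeds with retention of alkene geometry, and the weakly basic organozinc should spare the butenolide and its C5 stereocentre.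

Step 13
Reactants: 24 (5R)-5-[(2E)-5-[(2S)-2,8-dimethyl-6-(triisopropylsilyloxy)-2H-chromen-2-yl]-2-methylpent-2-en-1-yl]-3-(4-methylpent-3-en-1-yl)furan-2(5H)-one
Product: 25 tuberatolide B, (5R)-5-[(2E)-5-[(2S)-6-hydroxy-2,8-dimethyl-2H-chromen-2-yl]-2-methylpent-2-en-1-yl]-3-(4-methylpent-3-en-1-yl)furan-2(5H)-one
Conditions: TBAF, AcOH, THF, 0 °C
Reagents that add atoms: none
Why: fluoride desilylation cleaves the aryl silyl ether rapidly, and acetic acid buffering should keep phenoxide and fluoride from epimerising the butenolide.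

Compound list
1 | 2-methylbenzene-1,4-diol | Cc1cc(O)ccc1O | starting material
2 | 2-methyl-4-(triisopropylsilyloxy)phenol | Cc1cc(O[Si](C(C)C)(C(C)C)C(C)C)ccc1O | intermediate
3 | 2-hydroxy-3-methyl-5-(triisopropylsilyloxy)benzaldehyde | Cc1cc(O[Si](C(C)C)(C(C)C)C(C)C)cc(C=O)c1O | intermediate
4 | 3-methylbut-3-en-1-ol | CC(=C)CCO | starting material
5 | oxocarbenium ion from 3 and 4 | C=C(C)CC[O+]=Cc1cc(O[Si](C(C)C)(C(C)C)C(C)C)cc(C)c1O | intermediate
6 | (2R)-2-aryl-4-methyltetrahydropyran-4-yl cation | C[C+]1CCO[C@H](C1)c1cc(O[Si](C(C)C)(C(C)C)C(C)C)cc(C)c1O | intermediate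
7 | (2S,6R)-2,10-dimethyl-8-(triisopropylsilyloxy)-3,4-dihydro-2H,6H-2,6-methano-1,5-benzodioxocine | C[C@]12CCO[C@H](C1)c1cc(O[Si](C(C)C)(C(C)C)C(C)C)cc(C)c1O2 | intermediate
8 | trimethylsilyl ether of 9 | C[Si](C)(C)OCC[C@@]1(C)C=Cc2cc(O[Si](C(C)C)(C(C)C)C(C)C)cc(C)c2O1 | intermediate
9 | 2-[(2S)-2,8-dimethyl-6-(triisopropylsilyloxy)-2H-chromen-2-yl]ethan-1-ol | OCC[C@@]1(C)C=Cc2cc(O[Si](C(C)C)(C(C)C)C(C)C)cc(C)c2O1 | intermediate
10 | (2S)-2-(2-iodoethyl)-2,8-dimethyl-6-(triisopropylsilyloxy)-2H-chromene | ICC[C@@]1(C)C=Cc2cc(O[Si](C(C)C)(C(C)C)C(C)C)cc(C)c2O1 | intermediate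
11 | (R)-epichlorohydrin | ClC[C@H]1CO1 | starting material
12 | (2R)-1-chloropent-4-yn-2-ol | ClC[C@H](O)CC#C | intermediate
13 | (E)-alkenyl(dimethyl)alane, as its dimethylaluminium alkoxide | ClC[C@H](O[Al](C)C)C/C(C)=C/[Al](C)C | intermediate
14 | (2R,4E)-1-chloro-5-iodo-4-methylpent-4-en-2-ol | ClC[C@H](O)C/C(C)=C/I | intermediate
15 | (2R)-2-[(2E)-3-iodo-2-methylprop-2-en-1-yl]oxirane | I/C=C(C)/C[C@@H]1CO1 | intermediate
16 | (phenylsulfanyl)acetic acid | OC(=O)CSc1ccccc1 | starting material
17 | (4R,6E)-4-hydroxy-7-iodo-6-methyl-2-(phenylsulfanyl)hept-6-enoic acid | OC(=O)C(Sc1ccccc1)C[C@H](O)C/C(C)=C/I | intermediate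
18 | (5R)-5-[(2E)-3-iodo-2-methylprop-2-en-1-yl]-3-(phenylsulfanyl)oxolan-2-one | O=C1O[C@H](C/C(C)=C/I)CC1Sc1ccccc1 | intermediate
19 | 5-bromo-2-methylpent-2-ene | CC(C)=CCCBr | starting material
20 | (5R)-5-[(2E)-3-iodo-2-methylprop-2-en-1-yl]-3-(4-methylpent-3-en-1-yl)-3-(phenylsulfanyl)oxolan-2-one | O=C1O[C@H](C/C(C)=C/I)CC1(CCC=C(C)C)Sc1ccccc1 | intermediate
21 | sulfoxide of 20 | O=C1O[C@H](C/C(C)=C/I)CC1(CCC=C(C)C)S(=O)c1ccccc1 | intermediate
22 | (5R)-5-[(2E)-3-iodo-2-methylprop-2-en-1-yl]-3-(4-methylpent-3-en-1-yl)furan-2(5H)-one | CC(C)=CCCC1=C[C@@H](C/C(C)=C/I)OC1=O | intermediate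
23 | alkylzinc iodide from 10 | I[Zn]CC[C@@]1(C)C=Cc2cc(O[Si](C(C)C)(C(C)C)C(C)C)cc(C)c2O1 | intermediate
24 | triisopropylsilyl ether of tuberatolide B | CC(C)=CCCC1=C[C@@H](C/C(C)=C/CC[C@@]2(C)C=Cc3cc(O[Si](C(C)C)(C(C)C)C(C)C)cc(C)c3O2)OC1=O | intermediate
25 | tuberatolide B | CC(C)=CCCC1=C[C@@H](C/C(C)=C/CC[C@@]2(C)C=Cc3cc(O)cc(C)c3O2)OC1=O | target

Total step count: 13.
Longest linear sequence: 8 steps (steps 6 to 13, from (R)-epichlorohydrin 11); the chromene branch needs 7 (steps 1 to 5, then 12 and 13).

Steps most likely to fail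

Step 3 (Proposed new method). Proton loss from the cation may outrun its capture by the phenol, so that the reaction stalls at the alkene stage. Reversible ionisation of the benzylic C4–O bond under the strong acid, before the second ring has closed, may also erode the enantiomeric purity. The fallback uses known chemistry and sets out from 3 and 4. The established catalytic asymmetric Prins cyclization with a milder confined imino-imidodiphosphate acid is stopped at 2-methyl-6-[(2R)-4-methylideneoxan-2-yl]-4-(triisopropylsilyloxy)phenol F1, which is isolated. The O1–C2 bond is then made without acid by intramolecular Markovnikov oxymercuration with Hg(O2CCF3)2 in CH2Cl2, which should give the alkylmercury trifluoroacetate F2 (mercury on the C2 methyl carbon of the bridged skeleton). Reductive demercuration with NaBH4 and aqueous NaOH comes back to the route at 7.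

Step 4. The ionisation may be reversed by re-closure of the bridge faster than deprotonation at C3, or the tertiary O1–C2 ether may ionise instead and open the chroman ring. The fallback sets out from 7. Lewis-acid acetolysis of the benzylic ether (Ac2O, FeCl3 cat., 0 °C) should give 2-[(2S)-4-acetoxy-2,8-dimethyl-6-(triisopropylsilyloxy)chroman-2-yl]ethyl acetate F3, in which the side-chain oxygen can no longer return. Acid-catalysed elimination of acetic acid (TsOH cat., toluene, 80 °C) should give 2-[(2S)-2,8-dimethyl-6-(triisopropylsilyloxy)-2H-chromen-2-yl]ethyl acetate F4. Reduction with i-Bu2AlH in CH2Cl2 at −78 °C frees the alcohol and comes back to the route at 9.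

Step 12. Zinc insertion or transmetallation may be slow against the hindered trisubstituted iodoalkene, so that protodemetallation and homocoupling take over, and the organometallic may deprotonate the butenolide at C5. The fallback sets out from 10. Dehydroiodination (KOt-Bu, THF, 0 °C) should give (2S)-2-ethenyl-2,8-dimethyl-6-(triisopropylsilyloxy)-2H-chromene F5. Hydroboration of its terminal alkene with 9-borabicyclo[3.3.1]nonane in THF should give 9-{2-[(2S)-2,8-dimethyl-6-(triisopropylsilyloxy)-2H-chromen-2-yl]ethyl}-9-borabicyclo[3.3.1]nonane F6. Suzuki–Miyaura coupling of F6 with 22 (PdCl2(dppf), AsPh3, aq. K3PO4, DMF, rt) comes back to the route at 24.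

Further compounds
F1 | step 3 | 2-methyl-6-[(2R)-4-methylideneoxan-2-yl]-4-(triisopropylsilyloxy)phenol | C=C1CCO[C@H](C1)c1cc(O[Si](C(C)C)(C(C)C)C(C)C)cc(C)c1O
F2 | step 3 | alkylmercury trifluoroacetate of the bridged ether (mercury on the C2 methyl carbon of 7) | FC(F)(F)C(=O)O[Hg]C[C@]12CCO[C@H](C1)c1cc(O[Si](C(C)C)(C(C)C)C(C)C)cc(C)c1O2
F3 | step 4 | 2-[(2S)-4-acetoxy-2,8-dimethyl-6-(triisopropylsilyloxy)chroman-2-yl]ethyl acetate (C4 epimers) | CC(=O)OCC[C@@]1(C)CC(OC(C)=O)c2cc(O[Si](C(C)C)(C(C)C)C(C)C)cc(C)c2O1
F4 | step 4 | 2-[(2S)-2,8-dimethyl-6-(triisopropylsilyloxy)-2H-chromen-2-yl]ethyl acetate | CC(=O)OCC[C@@]1(C)C=Cc2cc(O[Si](C(C)C)(C(C)C)C(C)C)cc(C)c2O1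
F5 | step 12 | (2S)-2-ethenyl-2,8-dimethyl-6-(triisopropylsilyloxy)-2H-chromene | C=C[C@@]1(C)C=Cc2cc(O[Si](C(C)C)(C(C)C)C(C)C)cc(C)c2O1
F6 | step 12 | 9-{2-[(2S)-2,8-dimethyl-6-(triisopropylsilyloxy)-2H-chromen-2-yl]ethyl}-9-borabicyclo[3.3.1]nonane | B1(CC[C@@]2(C)C=Cc3cc(O[Si](C(C)C)(C(C)C)C(C)C)cc(C)c3O2)C2CCCC1CCC2
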